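Both flavanone rings are disconnected at C3–C4 and O1–C2 into a salicylaldehyde (ring A, with the free O1–H ortho to the formyl carbon that becomes C4) and a terminal aryl alkyne (C2, C3 and ring B).
Each ring is then made in one flask: rhodium-catalysed alkyne hydroacylation gives the (E)-2′-hydroxychalcone, and a chiral bifunctional thiourea closes it by oxa-Michael addition and sets C2 as S.
The enabling feature in unit 2 is the single free phenolic oxygen O1 on ring A′, flanked by the formyl carbon (future C4) and the biaryl carbon C8. It chelates rhodium for formyl C–H activation, and being the only free hydroxyl it can close only to the 8-aryl isomer.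
The biaryl bond (C2′ of ring B to C8 of ring A′) comes from a Suzuki–Miyaura coupling of iodosalicylaldehyde 3 with boronate 9, whose alkyne is masked as a silyl alkyne; salicylaldehyde 2 supplies ring A of both units.
Ring order: biaryl B–A′, then ring C′ of unit 2 (key step), then ring C of unit 1 (same reaction with 2), then removal of three MOM ethers.

Key step: step 9

Remark: the target string fixes C2 of both flavanone units as S but leaves the tetra-ortho-substituted biaryl axis undefined; the axis is not controlled here, so compounds from 10 onward may be mixtures of atropisomers that all carry the stated centres.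

Step 1
Reactants: 1 2,6-dihydroxy-4-methoxybenzaldehyde
Product: 2 2-hydroxy-4-methoxy-6-(methoxymethoxy)benzaldehyde
Conditions: MOMCl (1.05 equiv), iPr2NEt, CH2Cl2, 0 °C
Reagents that add atoms: chloromethyl methyl ether (MOMCl), COCCl
Why: O-alkylation of a phenol (MOM protection) at one of two equivalent hydroxyl groups, which should stop at the mono-ether because the remaining hydroxyl is held in a hydrogen bond to the aldehyde and is much less nucleophilic.

Step 2
Reactants: 2 2-hydroxy-4-methoxy-6-(methoxymethoxy)benzaldehyde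
Product: 3 2-hydroxy-3-iodo-4-methoxy-6-(methoxymethoxy)benzaldehyde
Conditions: NIS (1.05 equiv), DMF, 0 °C → rt
Reagents that add atoms: N-iodosuccinimide (NIS), O=C1CCC(=O)N1I
Why: Electrophilic aromatic iodination, expected ortho to the free chelated phenol at C3 (between OH and OMe) and not at the more crowded C5 (between OMe and OMOM), in line with the halogenation pattern of 2-hydroxy-4,6-dialkoxyaryl carbonyl compounds, so that the free hydroxyl ends up next to the future biaryl bond.

Step 3
Reactants: 4 2-bromo-3,4-dimethoxybenzaldehyde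
Product: 5 2-bromo-1-ethynyl-3,4-dimethoxybenzene
Conditions: MeC(O)C(N2)P(O)(OMe)2, K2CO3, MeOH, rt
Reagents that add atoms: dimethyl (1-diazo-2-oxopropyl)phosphonate (Ohira–Bestmann reagent), CC(=O)C(=[N+]=[N-])P(=O)(OC)OC
Why: Seyferth–Gilbert homologation in its Ohira–Bestmann form, which converts a non-enolisable aromatic aldehyde into the terminal alkyne under mild base that leaves the aryl bromide untouched.

Step 4
Reactants: 5 2-bromo-1-ethynyl-3,4-dimethoxybenzene
Product: 7 [(2-bromo-3,4-dimethoxyphenyl)ethynyl]triisopropylsilane, via lithium acetylide 6 (not isolated)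
Conditions: LiN(SiMe3)2, THF, −78 °C; then iPr3SiOTf, −78 °C → rt
Reagents that add atoms: triisopropylsilyl trifluoromethanesulfonate (TIPSOTf), CC(C)[Si](OS(=O)(=O)C(F)(F)F)(C(C)C)C(C)C
Why: Deprotonation of the terminal alkyne with a non-nucleophilic amide base (no bromine–lithium exchange) and C-silylation of the acetylide gives a bulky silyl alkyne that should stay inert in the cross-coupling and in the first hydroacylation.

Step 5
Reactants: 7 [(2-bromo-3,4-dimethoxyphenyl)ethynyl]triisopropylsilane
Product: 9 2-[2,3-dimethoxy-6-(triisopropylsilylethynyl)phenyl]-4,4,5,5-tetramethyl-1,3,2-dioxaborolane, via aryllithium 8 (not isolated)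
Conditions: n-BuLi, THF, −78 °C; then iPrOBpin, −78 °C → rt; H2O work-up
Reagents that add atoms: 2-isopropoxy-4,4,5,5-tetramethyl-1,3,2-dioxaborolane (iPrOBpin), CC(C)OB1OC(C)(C)C(C)(C)O1
Why: Bromine–lithium exchange followed by electrophilic borylation of the aryllithium, a route to doubly ortho-substituted aryl boronates that does not depend on a slow palladium-catalysed borylation.

Step 6
Reactants: 3 2-hydroxy-3-iodo-4-methoxy-6-(methoxymethoxy)benzaldehyde, 9 2-[2,3-dimethoxy-6-(triisopropylsilylethynyl)phenyl]-4,4,5,5-tetramethyl-1,3,2-dioxaborolane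
Product: 10 3-[2,3-dimethoxy-6-(triisopropylsilylethynyl)phenyl]-2-hydroxy-4-methoxy-6-(methoxymethoxy)benzaldehyde
Conditions: Pd(OAc)2 (5 mol%), SPhos (10 mol%), K3PO4, toluene/H2O, 90 °C
Reagents that add atoms: none
Why: Suzuki–Miyaura coupling with a bulky electron-rich dialkylbiarylphosphine of the kind used for tetra-ortho-substituted biaryls, the linear alkynyl group keeping one of the four ortho positions sterically small.

Step 7
Reactants: 11 4-hydroxy-3,5-dimethoxybenzaldehyde (syringaldehyde)
Product: 12 3,5-dimethoxy-4-(methoxymethoxy)benzaldehyde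
Conditions: MOMCl, iPr2NEt, CH2Cl2, 0 °C → rt
Reagents that add atoms: chloromethyl methyl ether (MOMCl), COCCl
Why: O-alkylation (MOM protection) of the only phenol, which would otherwise deactivate the aldehyde as its phenoxide in step 8 and compete for rhodium in step 9.

Step 8
Reactants: 12 3,5-dimethoxy-4-(methoxymethoxy)benzaldehyde
Product: 13 5-ethynyl-1,3-dimethoxy-2-(methoxymethoxy)benzene
Conditions: MeC(O)C(N2)P(O)(OMe)2, K2CO3, MeOH, rt
Reagents that add atoms: dimethyl (1-diazo-2-oxopropyl)phosphonate (Ohira–Bestmann reagent), CC(=O)C(=[N+]=[N-])P(=O)(OC)OC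
Why: Seyferth–Gilbert homologation in its Ohira–Bestmann form, reliable for electron-rich aromatic aldehydes and compatible with the MOM ether.

Step 9
Reactants: 10 3-[2,3-dimethoxy-6-(triisopropylsilylethynyl)phenyl]-2-hydroxy-4-methoxy-6-(methoxymethoxy)benzaldehyde, 13 5-ethynyl-1,3-dimethoxy-2-(methoxymethoxy)benzene
Product: 15 (2S)-8-[2,3-dimethoxy-6-(triisopropylsilylethynyl)phenyl]-2-[3,5-dimethoxy-4-(methoxymethoxy)phenyl]-7-methoxy-5-(methoxymethoxy)-2,3-dihydro-4H-chromen-4-one, via (E)-2′-hydroxychalcone 14 (not isolated)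
Conditions: 13 (1.5 equiv), [RhCl(cod)]2 (2.5 mol%), Fe(C5H4PPh2)2 (dppf, 5 mol%), Na2CO3 (10 mol%), toluene, 80 °C; then −20 °C, quinidine-derived 3,5-bis(trifluoromethyl)phenyl thiourea (20 mol%)
Reagents that add atoms: none
Why: The phenoxide of 10 binds monovalent rhodium, oxidative addition of the neighbouring formyl C–H bond gives a five-membered acyl(hydrido)rhodium chelate, syn-hydrometalation of the terminal alkyne of 13 places rhodium on the terminal carbon, and C–C reductive elimination forms the C3–C4 bond and releases (E)-chalcone 14, whose phenol is then added to C2 by the bifunctional thiourea (quinuclidine as general base, thiourea hydrogen-bonded to the enone carbonyl). The closest known reaction type is the tandem rhodium-catalysed alkyne hydroacylation of salicylaldehydes and oxa-Michael addition that gives chroman-4-ones, joined here to the cinchona–thiourea-catalysed cyclisation of 2′-hydroxychalcones to flavanones. The pyranone ring closes by a 6-endo-trig oxa-Michael addition (O1 to C2), helped by the 6′-alkoxy group, which twists the chalcone out of conjugation and makes the flavanone the more stable isomer. The new stereocentre C2 is set as S by the catalyst alone, through face-selective delivery of the phenol inside the hydrogen-bonded ion pair; the quinine-derived pseudoenantiomer would give the 2R series, so the catalyst series is assigned on a model chalcone before use, and the biaryl axis is not expected to override it. The step needs linear regiochemistry in the hydroacylation (steric preference of rhodium for the terminal alkyne carbon), chemoselectivity for alkyne 13 over the internal silyl alkyne (shielded by the triisopropylsilyl group and the flanking ring), and closure through O1 only, which is secured because the other oxygen ortho to the carbonyl is a MOM ether. Racemic background cyclisation should be held back by the low base loading of the first stage and the low temperature of the second.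

Step 10
Reactants: 15 (2S)-8-[2,3-dimethoxy-6-(triisopropylsilylethynyl)phenyl]-2-[3,5-dimethoxy-4-(methoxymethoxy)phenyl]-7-methoxy-5-(methoxymethoxy)-2,3-dihydro-4H-chromen-4-one
Product: 16 (2S)-8-(6-ethynyl-2,3-dimethoxyphenyl)-2-[3,5-dimethoxy-4-(methoxymethoxy)phenyl]-7-methoxy-5-(methoxymethoxy)-2,3-dihydro-4H-chromen-4-one
Conditions: Bu4NF, AcOH (1:1), THF, 0 °C → rt
Reagents that add atoms: none
Why: Fluoride-induced protodesilylation of the alkynylsilane, buffered with acetic acid so that no base strong enough to open the flavanone by β-elimination is present and the C2 centre is kept.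

Step 11
Reactants: 16 (2S)-8-(6-ethynyl-2,3-dimethoxyphenyl)-2-[3,5-dimethoxy-4-(methoxymethoxy)phenyl]-7-methoxy-5-(methoxymethoxy)-2,3-dihydro-4H-chromen-4-one, 2 2-hydroxy-4-methoxy-6-(methoxymethoxy)benzaldehyde
Product: 18 tris-MOM ether of the target, (2S)-2-{3,4-dimethoxy-2-[(2S)-2-[3,5-dimethoxy-4-(methoxymethoxy)phenyl]-7-methoxy-5-(methoxymethoxy)-4-oxo-3,4-dihydro-2H-chromen-8-yl]phenyl}-7-methoxy-5-(methoxymethoxy)-2,3-dihydro-4H-chromen-4-one, via (E)-2′-hydroxychalcone 17 (not isolated)
Conditions: 2 (1.5 equiv), [RhCl(cod)]2 (2.5 mol%), Fe(C5H4PPh2)2 (dppf, 5 mol%), Na2CO3 (10 mol%), toluene, 80 °C; then −20 °C, quinidine-derived 3,5-bis(trifluoromethyl)phenyl thiourea (20 mol%)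
Reagents that add atoms: none
Why: The same tandem as step 9, in which hydroacylation of the terminal alkyne of 16 by the phenoxide-chelated acyl rhodium hydride from 2 gives (E)-chalcone 17 and the thiourea-catalysed 6-endo-trig oxa-Michael addition sets C2 of unit 1 as S under catalyst control, while the first flavanone, which has no free phenol and is not enolised by the weak bases present, should keep its configuration.

Step 12
Reactants: 18 tris-MOM ether of the target
Product: 19 target, (2S)-2-{2-[(2S)-5-hydroxy-2-(4-hydroxy-3,5-dimethoxyphenyl)-7-methoxy-4-oxo-3,4-dihydro-2H-chromen-8-yl]-3,4-dimethoxyphenyl}-5-hydroxy-7-methoxy-2,3-dihydro-4H-chromen-4-one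
Conditions: HCl (3 M aq), MeOH/THF, 45 °C
Reagents that add atoms: none
Why: Acid-catalysed acetal cleavage removes all three MOM ethers, and the two flavanone centres, which are labile mainly to base-induced ring opening, should be unaffected.

Compound list
1 | 2,6-dihydroxy-4-methoxybenzaldehyde | COc1cc(O)c(C=O)c(O)c1 | starting material
2 | 2-hydroxy-4-methoxy-6-(methoxymethoxy)benzaldehyde | COCOc1cc(OC)cc(O)c1C=O | intermediate
3 | 2-hydroxy-3-iodo-4-methoxy-6-(methoxymethoxy)benzaldehyde | COCOc1cc(OC)c(I)c(O)c1C=O | intermediate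
4 | 2-bromo-3,4-dimethoxybenzaldehyde | COc1ccc(C=O)c(Br)c1OC | starting material
5 | 2-bromo-1-ethynyl-3,4-dimethoxybenzene | COc1ccc(C#C)c(Br)c1OC | intermediate
6 | lithium (2-bromo-3,4-dimethoxyphenyl)acetylide | COc1ccc(C#C[Li])c(Br)c1OC | intermediate
7 | [(2-bromo-3,4-dimethoxyphenyl)ethynyl]triisopropylsilane | COc1ccc(C#C[Si](C(C)C)(C(C)C)C(C)C)c(Br)c1OC | intermediate
8 | [2,3-dimethoxy-6-(triisopropylsilylethynyl)phenyl]lithium | COc1ccc(C#C[Si](C(C)C)(C(C)C)C(C)C)c([Li])c1OC | intermediate
9 | 2-[2,3-dimethoxy-6-(triisopropylsilylethynyl)phenyl]-4,4,5,5-tetramethyl-1,3,2-dioxaborolane | COc1ccc(C#C[Si](C(C)C)(C(C)C)C(C)C)c(B2OC(C)(C)C(C)(C)O2)c1OC | intermediate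
10 | 3-[2,3-dimethoxy-6-(triisopropylsilylethynyl)phenyl]-2-hydroxy-4-methoxy-6-(methoxymethoxy)benzaldehyde | COCOc1cc(OC)c(-c2c(C#C[Si](C(C)C)(C(C)C)C(C)C)ccc(OC)c2OC)c(O)c1C=O | intermediate
11 | 4-hydroxy-3,5-dimethoxybenzaldehyde (syringaldehyde) | COc1cc(C=O)cc(OC)c1O | starting material
12 | 3,5-dimethoxy-4-(methoxymethoxy)benzaldehyde | COCOc1c(OC)cc(C=O)cc1OC | intermediate
13 | 5-ethynyl-1,3-dimethoxy-2-(methoxymethoxy)benzene | COCOc1c(OC)cc(C#C)cc1OC | intermediate
14 | (E)-1-{3-[2,3-dimethoxy-6-(triisopropylsilylethynyl)phenyl]-2-hydroxy-4-methoxy-6-(methoxymethoxy)phenyl}-3-[3,5-dimethoxy-4-(methoxymethoxy)phenyl]prop-2-en-1-one | COCOc1cc(OC)c(-c2c(C#C[Si](C(C)C)(C(C)C)C(C)C)ccc(OC)c2OC)c(O)c1C(=O)/C=C/c1cc(OC)c(OCOC)c(OC)c1 | intermediate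
15 | (2S)-8-[2,3-dimethoxy-6-(triisopropylsilylethynyl)phenyl]-2-[3,5-dimethoxy-4-(methoxymethoxy)phenyl]-7-methoxy-5-(methoxymethoxy)-2,3-dihydro-4H-chromen-4-one | CC(C)[Si](C#Cc1ccc(OC)c(OC)c1-c1c(OC)cc(OCOC)c2c1O[C@H](c1cc(OC)c(OCOC)c(OC)c1)CC2=O)(C(C)C)C(C)C | intermediate
16 | (2S)-8-(6-ethynyl-2,3-dimethoxyphenyl)-2-[3,5-dimethoxy-4-(methoxymethoxy)phenyl]-7-methoxy-5-(methoxymethoxy)-2,3-dihydro-4H-chromen-4-one | C#Cc1ccc(OC)c(OC)c1-c1c(OC)cc(OCOC)c2c1O[C@H](c1cc(OC)c(OCOC)c(OC)c1)CC2=O | intermediate
17 | (E)-1-[2-hydroxy-4-methoxy-6-(methoxymethoxy)phenyl]-3-{3,4-dimethoxy-2-[(2S)-2-[3,5-dimethoxy-4-(methoxymethoxy)phenyl]-7-methoxy-5-(methoxymethoxy)-4-oxo-3,4-dihydro-2H-chromen-8-yl]phenyl}prop-2-en-1-one | COCOc1cc(OC)cc(O)c1C(=O)/C=C/c1ccc(OC)c(OC)c1-c1c(OC)cc(OCOC)c2c1O[C@H](c1cc(OC)c(OCOC)c(OC)c1)CC2=O | intermediate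
18 | tris-MOM ether of the target (both C2 centres S) | COc1cc(OCOC)c2c(c1)O[C@H](c1ccc(OC)c(OC)c1-c1c(OC)cc(OCOC)c3c1O[C@H](c1cc(OC)c(OCOC)c(OC)c1)CC3=O)CC2=O | intermediate
19 | target, (2S)-2-{2-[(2S)-5-hydroxy-2-(4-hydroxy-3,5-dimethoxyphenyl)-7-methoxy-4-oxo-3,4-dihydro-2H-chromen-8-yl]-3,4-dimethoxyphenyl}-5-hydroxy-7-methoxy-2,3-dihydro-4H-chromen-4-one | COc1cc(O)c2c(c1)O[C@H](c1ccc(OC)c(OC)c1-c1c(OC)cc(O)c3c1O[C@H](c1cc(OC)c(O)c(OC)c1)CC3=O)CC2=O | target

Total step count: 12. Longest linear sequence: 8 steps (steps 3, 4, 5, 6, 9, 10, 11 and 12, from 4).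

Steps most likely to fail

Step 9. The closure of a hindered, non-activated 2′-hydroxychalcone may proceed with low enantioselectivity, racemic cyclisation may already start during the hydroacylation stage, and the hydroacylation may give some branched enone. The fallback sets out from 10 and comes back at 15. Roskamp homologation of aldehyde 10 with allyl diazoacetate (SnCl2 cat., CH2Cl2) should give the allyl β-keto ester F1. Knoevenagel condensation of F1 with aldehyde 12 (piperidinium acetate, toluene, molecular sieves) should give the alkylidene β-keto ester F2, a doubly activated acceptor of the class for which cinchona–thiourea oxa-Michael catalysis is best established. Cyclisation with the same thiourea (toluene, −25 °C) should give the allyl (2S)-4-oxochromane-3-carboxylate F3. Deallylation with Pd(PPh3)4 and morpholine (THF, rt) and decarboxylation of the β-keto acid on gentle warming, which passes through the enol and leaves C2 untouched, should give 15.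

Step 11. Hydroacylation of the hindered ortho-aryl alkyne may be slow, prolonged heating with base may erode C2 of the first flavanone, and the second closure may be poorly selective. The fallback sets out from 16 and 2 and comes back at 17, which is then isolated and cyclised to 18 under the second-stage conditions of step 11. Semi-hydrogenation of 16 (H2, Pd/CaCO3 poisoned with Pb(OAc)2, quinoline, EtOAc) should give the styrene F4. Addition of vinylmagnesium bromide (2.2 equiv, THF, −78 °C) to 2 should give the allylic alcohol F5, and MnO2 (CH2Cl2, rt) should oxidise it to the aryl vinyl ketone F6, used at once. Cross-metathesis of F4 with F6 (second-generation Hoveyda–Grubbs catalyst, CH2Cl2, 40 °C), a neutral and base-free enone synthesis, should give (E)-chalcone 17.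

Step 6. Transmetalation at the doubly ortho-substituted boronate may be slow, so that protodeboronation, hydrodeiodination or palladium-mediated heteroannulation of the o-iodophenol with the alkyne takes over. The fallback sets out from 7 (through aryllithium 8) and 2 and comes back at 10 without the iodide 3. Trapping of 8 with Bu3SnCl should give the arylstannane F7. Tin–lead exchange (Pb(OAc)4, Hg(OAc)2 cat., CHCl3) should give the aryllead triacetate F8. Ortho-C-arylation of phenol 2 by F8 (pyridine, CHCl3, 40 °C), a ligand coupling on tetravalent lead that works on hindered 3,5-dioxygenated phenols, should give 10 directly; the only free ortho position of 2 is the required one.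

Further compounds
F1 | step 9 | allyl 3-{3-[2,3-dimethoxy-6-(triisopropylsilylethynyl)phenyl]-2-hydroxy-4-methoxy-6-(methoxymethoxy)phenyl}-3-oxopropanoate | C=CCOC(=O)CC(=O)c1c(O)c(-c2c(C#C[Si](C(C)C)(C(C)C)C(C)C)ccc(OC)c2OC)c(OC)cc1OCOC
F2 | step 9 | allyl 2-{3-[2,3-dimethoxy-6-(triisopropylsilylethynyl)phenyl]-2-hydroxy-4-methoxy-6-(methoxymethoxy)benzoyl}-3-[3,5-dimethoxy-4-(methoxymethoxy)phenyl]prop-2-enoate (alkene geometry not fixed) | C=CCOC(=O)C(=Cc1cc(OC)c(OCOC)c(OC)c1)C(=O)c1c(O)c(-c2c(C#C[Si](C(C)C)(C(C)C)C(C)C)ccc(OC)c2OC)c(OC)cc1OCOC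
F3 | step 9 | allyl (2S)-8-[2,3-dimethoxy-6-(triisopropylsilylethynyl)phenyl]-2-[3,5-dimethoxy-4-(methoxymethoxy)phenyl]-7-methoxy-5-(methoxymethoxy)-4-oxo-3,4-dihydro-2H-chromene-3-carboxylate (C3 epimerisable, 2,3-trans expected) | CC(C)[Si](C#Cc1ccc(OC)c(OC)c1-c1c(OC)cc(OCOC)c2c1O[C@H](c1cc(OC)c(OCOC)c(OC)c1)C(C(=O)OCC=C)C2=O)(C(C)C)C(C)C
F4 | step 11 | (2S)-8-(6-ethenyl-2,3-dimethoxyphenyl)-2-[3,5-dimethoxy-4-(methoxymethoxy)phenyl]-7-methoxy-5-(methoxymethoxy)-2,3-dihydro-4H-chromen-4-one | C=Cc1ccc(OC)c(OC)c1-c1c(OC)cc(OCOC)c2c1O[C@H](c1cc(OC)c(OCOC)c(OC)c1)CC2=O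
F5 | step 11 | 2-(1-hydroxyprop-2-en-1-yl)-5-methoxy-3-(methoxymethoxy)phenol (racemic) | C=CC(O)c1c(O)cc(OC)cc1OCOC
F6 | step 11 | 1-[2-hydroxy-4-methoxy-6-(methoxymethoxy)phenyl]prop-2-en-1-one | C=CC(=O)c1c(O)cc(OC)cc1OCOC
F7 | step 6 | tributyl[2,3-dimethoxy-6-(triisopropylsilylethynyl)phenyl]stannane | CCCC[Sn](CCCC)(CCCC)c1c(C#C[Si](C(C)C)(C(C)C)C(C)C)ccc(OC)c1OC
F8 | step 6 | [2,3-dimethoxy-6-(triisopropylsilylethynyl)phenyl]lead triacetate | CC(=O)O[Pb](OC(C)=O)(OC(C)=O)c1c(C#C[Si](C(C)C)(C(C)C)C(C)C)ccc(OC)c1OC
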